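**Retrosynthetic overview**
1. Target 28 comes from its bis-TBS ether 27 by a final global desilylation.
2. The only ring, the γ-lactone, is closed at C3–C4: hydride conjugate addition to the ynoate of aldehyde 24, then intramolecular aldol of the allenolate, which sets C4 and the 3Z alkylidene.
3. Aldehyde 24 comes from ester 22, made by esterifying ynoic acid 10 (east fragment) with alcohol 20 (west fragment).
4. Acid 10 comes from geranyl acetate 1: allylic oxidation, catalytic asymmetric propargylation (side-chain carbinol), carboxylation.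
5. Alcohol 20 comes from L-ascorbic acid 11 through (S)-glyceraldehyde acetonide 16 and an isopropylidene Wittig reaction (C5 from the chiral pool).

Assumption: the (R)-configured phosphoric acid of step 3 is taken to deliver the propargyl group to the Re face of enal 3, as it does in allylboration of aldehydes.

**East fragment**

Step 1
Reactants: 1 geranyl acetate
Product: 2 (2E,6E)-8-hydroxy-3,7-dimethylocta-2,6-dien-1-yl acetate
Conditions: SeO2 (0.1 equiv), t-BuOOH (3 equiv), salicylic acid (0.1 equiv), CH2Cl2, rt, 36 h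
Reagents that add atoms: tert-butyl hydroperoxide, CC(C)(C)OO (the new oxygen, relayed by selenium dioxide, O=[Se]=O)
Why: Riley allylic oxidation (ene reaction, then [2,3]-sigmatropic shift) hits only the E-methyl of the electron-rich terminal alkene and spares the alkene next to the acetate.

Step 2
Reactants: 2 (2E,6E)-8-hydroxy-3,7-dimethylocta-2,6-dien-1-yl acetate
Product: 3 (2E,6E)-3,7-dimethyl-8-oxoocta-2,6-dien-1-yl acetate
Conditions: PhI(OAc)2 (1.1 equiv), 2,2,6,6-tetramethylpiperidin-1-oxyl (0.1 equiv), CH2Cl2, rt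
Reagents that add atoms: none
Why: Oxoammonium-mediated oxidation of the primary allylic alcohol stops at the enal and does not isomerise either alkene.

Step 3
Reactants: 3 (2E,6E)-3,7-dimethyl-8-oxoocta-2,6-dien-1-yl acetate
Product: 5 (2E,6E,8R)-8-hydroxy-3,7-dimethylundeca-2,6-dien-10-yn-1-yl acetate, via borate ester 4 (not isolated)
Conditions: allenylboronic acid pinacol ester (1.5 equiv), (R)-3,3′-bis(2,4,6-triisopropylphenyl)-1,1′-binaphthalene-2,2′-diyl hydrogen phosphate (10 mol %), 4 Å MS, toluene, −20 °C, 72 h; aq. NaHCO3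
Reagents that add atoms: allenylboronic acid pinacol ester, C=C=CB1OC(C)(C)C(C)(C)O1
Why: Chiral Brønsted-acid-catalysed propargylboration through a closed six-membered SE2′ transition state adds to the Re face of the enal and sets the 8R carbinol (ee to be checked by Mosher esters).

Step 4
Reactants: 5 (2E,6E,8R)-8-hydroxy-3,7-dimethylundeca-2,6-dien-10-yn-1-yl acetate
Product: 6 (2E,6E,8R)-3,7-dimethylundeca-2,6-dien-10-yne-1,8-diol
Conditions: K2CO3 (0.5 equiv), MeOH, 0 °C to rt
Reagents that add atoms: none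
Why: Base-catalysed transesterification removes the acetate, which would not survive n-BuLi in step 6, without touching the alkyne or the stereocenter.

Step 5
Reactants: 6 (2E,6E,8R)-3,7-dimethylundeca-2,6-dien-10-yne-1,8-diol
Product: 7 (2E,6E,8R)-1,8-bis(tert-butyldimethylsilyloxy)-3,7-dimethylundeca-2,6-dien-10-yne
Conditions: TBSCl (2.5 equiv), imidazole (5 equiv), DMF, rt, 16 h
Reagents that add atoms: tert-butyldimethylsilyl chloride, CC(C)(C)[Si](C)(C)Cl
Why: Double silylation protects both hydroxyls with groups that survive organolithium, copper hydride and oxidation and leave together at the end.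

Step 6
Reactants: 7 (2E,6E,8R)-1,8-bis(tert-butyldimethylsilyloxy)-3,7-dimethylundeca-2,6-dien-10-yne
Product: 10 (5R,6E,10E)-5,12-bis(tert-butyldimethylsilyloxy)-6,10-dimethyldodeca-6,10-dien-2-ynoic acid, via lithium acetylide 8 (not isolated), via lithium carboxylate 9 (not isolated)
Conditions: n-BuLi (1.05 equiv), THF, −78 °C; CO2 (g), −78 to 0 °C; cold 0.5 M HCl to pH 3
Reagents that add atoms: carbon dioxide, O=C=O
Why: Deprotonation of the terminal alkyne and carboxylation of the acetylide gives the 2-ynoic acid whose carboxyl carbon becomes the lactone carbonyl.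

**West fragment**

Step 7
Reactants: 11 L-ascorbic acid
Product: 12 L-gulono-1,4-lactone (all-cis 2,3-dihydroxy lactone)
Conditions: H2 (3.5 atm), 10 % Pd/C, H2O, 50 °C, 24 h
Reagents that add atoms: none
Why: Heterogeneous syn-hydrogenation of the enediol from the face opposite the side chain gives the gulono lactone; the side-chain carbinol that ends as C5 of the target is untouched.

Step 8
Reactants: 12 L-gulono-1,4-lactone
Product: 13 5,6-O-isopropylidene-L-gulono-1,4-lactone
Conditions: 2-methoxypropene (1.3 equiv), p-TsOH·H2O (cat.), DMF, 10 °C to rt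
Reagents that add atoms: 2-methoxypropene, COC(C)=C
Why: Kinetic acetalisation selects the terminal 1,2-diol and leaves the ring diol free for cleavage.

Step 9
Reactants: 13 5,6-O-isopropylidene-L-gulono-1,4-lactone
Product: 16 (S)-2,2-dimethyl-1,3-dioxolane-4-carbaldehyde, via glyoxylate ester 14 (not isolated), via threose acetonide 15 (not isolated)
Conditions: NaIO4 (2.1 equiv), H2O, pH 5.5 (NaOH), 0 °C to rt
Reagents that add atoms: none
Why: Malaprade cleavage of the ring diol, hydrolysis of the glyoxylate ester and a second periodate cleavage of the α-hydroxy aldehyde leave the S aldehyde with its stereocenter untouched.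

Step 10
Reactants: 16 (S)-2,2-dimethyl-1,3-dioxolane-4-carbaldehyde
Product: 18 (4R)-2,2-dimethyl-4-(2-methylprop-1-en-1-yl)-1,3-dioxolane, via oxaphosphetane 17 (not isolated)
Conditions: i-PrPPh3I (1.3 equiv), n-BuLi (1.25 equiv), THF, 0 °C; then 16, −78 °C to rt
Reagents that add atoms: isopropyltriphenylphosphonium iodide, CC(C)[P+](c1ccccc1)(c1ccccc1)c1ccccc1.[I-]
Why: Wittig olefination with the non-stabilised isopropylidene ylide installs the isobutenyl group at low temperature without epimerising the α-alkoxy centre (the descriptor changes to R only by priority).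

Step 11
Reactants: 18 (4R)-2,2-dimethyl-4-(2-methylprop-1-en-1-yl)-1,3-dioxolane
Product: 19 (2R)-4-methylpent-3-ene-1,2-diol
Conditions: AcOH/H2O 4:1, 40 °C; toluene azeotrope
Reagents that add atoms: none
Why: Mild acid-catalysed acetal hydrolysis frees the diol under conditions too weak to ionise the allylic C–O bond.

Step 12
Reactants: 19 (2R)-4-methylpent-3-ene-1,2-diol
Product: 20 (2R)-4-methyl-1-(triethylsilyloxy)pent-3-en-2-ol
Conditions: TESCl (1.05 equiv), imidazole (2 equiv), CH2Cl2, −78 to −30 °C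
Reagents that add atoms: triethylsilyl chloride, CC[Si](Cl)(CC)CC
Why: Silylation at low temperature selects the primary hydroxyl, and the TES group can later be removed in the presence of TBS ethers.

**Union and endgame**

Step 13
Reactants: 10 (5R,6E,10E)-5,12-bis(tert-butyldimethylsilyloxy)-6,10-dimethyldodeca-6,10-dien-2-ynoic acid; 20 (2R)-4-methyl-1-(triethylsilyloxy)pent-3-en-2-ol
Product: 22 (2R)-4-methyl-1-(triethylsilyloxy)pent-3-en-2-yl (5R,6E,10E)-5,12-bis(tert-butyldimethylsilyloxy)-6,10-dimethyldodeca-6,10-dien-2-ynoate, via O-acylisourea 21 (not isolated)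
Conditions: DCC (1.3 equiv), 4-(dimethylamino)pyridine (0.1 equiv), CH2Cl2, −20 to 0 °C
Reagents that add atoms: none
Why: Steglich esterification joins the two fragments at the secondary alcohol with retention, and the low temperature with little amine limits ynoate isomerisation.

Step 14
Reactants: 22 the TES-protected ynoate ester
Product: 23 (2R)-1-hydroxy-4-methylpent-3-en-2-yl (5R,6E,10E)-5,12-bis(tert-butyldimethylsilyloxy)-6,10-dimethyldodeca-6,10-dien-2-ynoate
Conditions: HF·pyridine, pyridine, THF, 0 °C, 1 h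
Reagents that add atoms: none
Why: Buffered fluoride cleaves the primary TES ether far faster than either TBS ether and is not basic enough to drive 1,2-acyl migration.

Step 15
Reactants: 23 the hydroxy ynoate ester
Product: 24 (2R)-4-methyl-1-oxopent-3-en-2-yl (5R,6E,10E)-5,12-bis(tert-butyldimethylsilyloxy)-6,10-dimethyldodeca-6,10-dien-2-ynoate
Conditions: Dess–Martin periodinane (1.3 equiv), NaHCO3 (5 equiv), CH2Cl2, 0 °C, 45 min; used at once
Reagents that add atoms: none
Why: Dess–Martin oxidation is non-basic, so the α-acyloxy β,γ-unsaturated aldehyde is formed without enolisation, epimerisation or alkene migration.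

Step 16
Reactants: 24 the α-acyloxy aldehyde ynoate
Product: 27 (3Z,4S,5R)-3-[(3R,4E,8E)-3,10-bis(tert-butyldimethylsilyloxy)-4,8-dimethyldeca-4,8-dien-1-ylidene]-4-hydroxy-5-(2-methylprop-1-en-1-yl)oxolan-2-one, via copper allenolate 25 (not isolated), via copper aldolate 26 (not isolated)
Conditions: [(Ph3P)CuH]6 (0.22 equiv, 1.3 hydride equiv), degassed toluene, −40 to 0 °C; sat. aq. NH4Cl
Reagents that add atoms: none
Why: Michael-type hydride addition to the ynoate gives a copper allenolate that closes the lactone by intramolecular aldol addition (reductive aldol cyclisation); attack anti to the CH2R terminus puts the side chain cis to the lactone carbonyl (3Z), and the copper-bound aldehyde oxygen turning away from the C5 isobutenyl group is expected to give the 4,5-trans (4S) alcohol.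

Step 17
Reactants: 27 the bis-TBS lactone
Product: 28 (3Z,4S,5R)-3-[(3R,4E,8E)-3,10-dihydroxy-4,8-dimethyldeca-4,8-dien-1-ylidene]-4-hydroxy-5-(2-methylprop-1-en-1-yl)oxolan-2-one (target)
Conditions: HF·pyridine (excess), pyridine, THF, 0 °C to rt, 12 h
Reagents that add atoms: none
Why: Buffered fluoride desilylation removes both TBS ethers without opening the lactone, adding to the alkylidene lactone or ionising the allylic alcohols.

**Compound list**

1 | geranyl acetate | CC(C)=CCC/C(C)=C/COC(C)=O | starting material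
2 | (2E,6E)-8-hydroxy-3,7-dimethylocta-2,6-dien-1-yl acetate | OC/C(C)=C/CC/C(C)=C/COC(C)=O | intermediate
3 | (2E,6E)-3,7-dimethyl-8-oxoocta-2,6-dien-1-yl acetate | O=C/C(C)=C/CC/C(C)=C/COC(C)=O | intermediate
4 | pinacol borate ester of alcohol 5 | C#CC[C@@H](OB1OC(C)(C)C(C)(C)O1)/C(C)=C/CC/C(C)=C/COC(C)=O | intermediate (not isolated)
5 | (2E,6E,8R)-8-hydroxy-3,7-dimethylundeca-2,6-dien-10-yn-1-yl acetate | C#CC[C@@H](O)/C(C)=C/CC/C(C)=C/COC(C)=O | intermediate
6 | (2E,6E,8R)-3,7-dimethylundeca-2,6-dien-10-yne-1,8-diol | C#CC[C@@H](O)/C(C)=C/CC/C(C)=C/CO | intermediate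
7 | (2E,6E,8R)-1,8-bis(tert-butyldimethylsilyloxy)-3,7-dimethylundeca-2,6-dien-10-yne | C#CC[C@@H](O[Si](C)(C)C(C)(C)C)/C(C)=C/CC/C(C)=C/CO[Si](C)(C)C(C)(C)C | intermediate
8 | lithium acetylide of 7 | [Li]C#CC[C@@H](O[Si](C)(C)C(C)(C)C)/C(C)=C/CC/C(C)=C/CO[Si](C)(C)C(C)(C)C | intermediate (not isolated)
9 | lithium carboxylate of acid 10 | [Li+].[O-]C(=O)C#CC[C@@H](O[Si](C)(C)C(C)(C)C)/C(C)=C/CC/C(C)=C/CO[Si](C)(C)C(C)(C)C | intermediate (not isolated)
10 | (5R,6E,10E)-5,12-bis(tert-butyldimethylsilyloxy)-6,10-dimethyldodeca-6,10-dien-2-ynoic acid | OC(=O)C#CC[C@@H](O[Si](C)(C)C(C)(C)C)/C(C)=C/CC/C(C)=C/CO[Si](C)(C)C(C)(C)C | intermediate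
11 | L-ascorbic acid | OC[C@H](O)[C@H]1OC(=O)C(O)=C1O | starting material
12 | L-gulono-1,4-lactone | OC[C@H](O)[C@H]1OC(=O)[C@@H](O)[C@H]1O | intermediate
13 | 5,6-O-isopropylidene-L-gulono-1,4-lactone | CC1(C)OC[C@H](O1)[C@H]2OC(=O)[C@@H](O)[C@H]2O | intermediate
14 | 2-O-glyoxyloyl-3,4-O-isopropylidene-L-threose | CC1(C)OC[C@H](O1)[C@H](C=O)OC(=O)C=O | intermediate (not isolated)
15 | 3,4-O-isopropylidene-L-threose | CC1(C)OC[C@H](O1)[C@H](C=O)O | intermediate (not isolated)
16 | (S)-2,2-dimethyl-1,3-dioxolane-4-carbaldehyde | CC1(C)OC[C@H](O1)C=O | intermediate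
17 | oxaphosphetane from 16 and the isopropylidene ylide, 4-[(4S)-2,2-dimethyl-1,3-dioxolan-4-yl]-3,3-dimethyl-2,2,2-triphenyl-1,2-oxaphosphetane | CC1(C)OC[C@H](O1)C1OP(c2ccccc2)(c2ccccc2)(c2ccccc2)C1(C)C | intermediate (not isolated)
18 | (4R)-2,2-dimethyl-4-(2-methylprop-1-en-1-yl)-1,3-dioxolane | CC1(C)OC[C@H](O1)C=C(C)C | intermediate
19 | (2R)-4-methylpent-3-ene-1,2-diol | OC[C@H](O)C=C(C)C | intermediate
20 | (2R)-4-methyl-1-(triethylsilyloxy)pent-3-en-2-ol | CC[Si](CC)(CC)OC[C@H](O)C=C(C)C | intermediate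
21 | O-acylisourea of acid 10 with DCC | O=C(OC(=NC1CCCCC1)NC1CCCCC1)C#CC[C@@H](O[Si](C)(C)C(C)(C)C)/C(C)=C/CC/C(C)=C/CO[Si](C)(C)C(C)(C)C | intermediate (not isolated)
22 | (2R)-4-methyl-1-(triethylsilyloxy)pent-3-en-2-yl (5R,6E,10E)-5,12-bis(tert-butyldimethylsilyloxy)-6,10-dimethyldodeca-6,10-dien-2-ynoate | CC(C)=C[C@H](CO[Si](CC)(CC)CC)OC(=O)C#CC[C@@H](O[Si](C)(C)C(C)(C)C)/C(C)=C/CC/C(C)=C/CO[Si](C)(C)C(C)(C)C | intermediate
23 | (2R)-1-hydroxy-4-methylpent-3-en-2-yl ester of acid 10 | CC(C)=C[C@H](CO)OC(=O)C#CC[C@@H](O[Si](C)(C)C(C)(C)C)/C(C)=C/CC/C(C)=C/CO[Si](C)(C)C(C)(C)C | intermediate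
24 | (2R)-4-methyl-1-oxopent-3-en-2-yl ester of acid 10 | CC(C)=C[C@H](C=O)OC(=O)C#CC[C@@H](O[Si](C)(C)C(C)(C)C)/C(C)=C/CC/C(C)=C/CO[Si](C)(C)C(C)(C)C | intermediate
25 | copper allenolate from hydride addition to 24 | CC(C)=C[C@H](C=O)OC(O[Cu])=C=CC[C@@H](O[Si](C)(C)C(C)(C)C)/C(C)=C/CC/C(C)=C/CO[Si](C)(C)C(C)(C)C | intermediate (not isolated)
26 | copper alkoxide of lactone 27 | CC(C)=C[C@H]1OC(=O)/C(=C\C[C@@H](O[Si](C)(C)C(C)(C)C)/C(C)=C/CC/C(C)=C/CO[Si](C)(C)C(C)(C)C)[C@@H]1O[Cu] | intermediate (not isolated)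
27 | (3Z,4S,5R)-3-[(3R,4E,8E)-3,10-bis(tert-butyldimethylsilyloxy)-4,8-dimethyldeca-4,8-dien-1-ylidene]-4-hydroxy-5-(2-methylprop-1-en-1-yl)oxolan-2-one | CC(C)=C[C@H]1OC(=O)/C(=C\C[C@@H](O[Si](C)(C)C(C)(C)C)/C(C)=C/CC/C(C)=C/CO[Si](C)(C)C(C)(C)C)[C@@H]1O | intermediate
28 | (3Z,4S,5R)-3-[(3R,4E,8E)-3,10-dihydroxy-4,8-dimethyldeca-4,8-dien-1-ylidene]-4-hydroxy-5-(2-methylprop-1-en-1-yl)oxolan-2-one | CC(C)=C[C@H]1OC(=O)/C(=C\C[C@@H](O)/C(C)=C/CC/C(C)=C/CO)[C@@H]1O | target

**Step count**
Total step count: 17.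
Longest linear sequence: 11 (steps 1–6 then 13–17; equally steps 7–12 then 13–17).

**Three steps most likely to fail**

Step 16 (reductive aldol cyclisation). The risks are 1,2-reduction of the aldehyde, a slow five-membered enolendo closure, and loss of the Z geometry or of 4,5-trans selectivity. The fallback sets out from ester 22 and comes back at lactone 27; it pre-forms the nucleophilic carbon with defined geometry instead of making it by hydride addition. Pd(PPh3)4-catalysed syn-hydrostannation of 22 (Bu3SnH, THF, 0 °C) gives the α-stannyl enoate F1. Iododestannylation (I2, CH2Cl2, 0 °C) gives, with retention, the α-iodo enoate F2, in which iodine is cis to the vinyl hydrogen. HF·pyridine/pyridine then frees the primary alcohol to give the hydroxy iodo ester F3, and Dess–Martin oxidation gives the iodo aldehyde F4. CrCl2 (4 equiv) with NiCl2 (2 mol %) in degassed DMF–THF closes the ring by an intramolecular Reformatsky-type (Nozaki–Hiyama–Kishi) addition of the α-metallated enoate carbon to the aldehyde, with retention of alkene geometry, to give 27.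

Step 3 (asymmetric propargylation). The α-branched enal may react slowly or with low ee. The fallback sets out from enal 3 and comes back at alcohol 5; it uses resolution instead of asymmetric catalysis. Barbier propargylation of 3 (propargyl bromide, Zn dust, THF/sat. aq. NH4Cl, 0 °C) gives the racemic homopropargylic alcohol F5. Sharpless kinetic resolution (Ti(OiPr)4, diisopropyl L-(+)-tartrate, t-BuOOH, 4 Å MS, CH2Cl2, −20 °C, about 55 % conversion) epoxidises the 8S enantiomer to the epoxy alcohol F6 and leaves 5 (8R), which is separated by chromatography.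

Step 13 (esterification of the 2-ynoic acid). The activated ynoic acid can isomerise to the allenoate, add the amine catalyst in conjugate fashion, or acylate the hindered allylic alcohol poorly. The fallback sets out from alkyne 7 and alcohol 20 and comes back at ester 22; it forms the ester C–O bond first and the ynoate C–C bond second, so acid 10 is not needed. Alcohol 20 with 4-nitrophenyl chloroformate and pyridine (CH2Cl2, 0 °C) gives the mixed carbonate F7. Lithium acetylide 8 (from 7, n-BuLi, THF, −78 °C) is added to F7 at −78 °C and displaces 4-nitrophenoxide to give 22.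

**Further compounds**

F1 | step 16 | (2R)-4-methyl-1-(triethylsilyloxy)pent-3-en-2-yl (2E,5R,6E,10E)-5,12-bis(tert-butyldimethylsilyloxy)-6,10-dimethyl-2-(tributylstannyl)dodeca-2,6,10-trienoate | CC(C)=C[C@H](CO[Si](CC)(CC)CC)OC(=O)/C(=C\C[C@@H](O[Si](C)(C)C(C)(C)C)/C(C)=C/CC/C(C)=C/CO[Si](C)(C)C(C)(C)C)[Sn](CCCC)(CCCC)CCCC
F2 | step 16 | (2R)-4-methyl-1-(triethylsilyloxy)pent-3-en-2-yl (2E,5R,6E,10E)-5,12-bis(tert-butyldimethylsilyloxy)-2-iodo-6,10-dimethyldodeca-2,6,10-trienoate | CC(C)=C[C@H](CO[Si](CC)(CC)CC)OC(=O)/C(I)=C\C[C@@H](O[Si](C)(C)C(C)(C)C)/C(C)=C/CC/C(C)=C/CO[Si](C)(C)C(C)(C)C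
F3 | step 16 | (2R)-1-hydroxy-4-methylpent-3-en-2-yl (2E,5R,6E,10E)-5,12-bis(tert-butyldimethylsilyloxy)-2-iodo-6,10-dimethyldodeca-2,6,10-trienoate | CC(C)=C[C@H](CO)OC(=O)/C(I)=C\C[C@@H](O[Si](C)(C)C(C)(C)C)/C(C)=C/CC/C(C)=C/CO[Si](C)(C)C(C)(C)C
F4 | step 16 | (2R)-4-methyl-1-oxopent-3-en-2-yl (2E,5R,6E,10E)-5,12-bis(tert-butyldimethylsilyloxy)-2-iodo-6,10-dimethyldodeca-2,6,10-trienoate | CC(C)=C[C@H](C=O)OC(=O)/C(I)=C\C[C@@H](O[Si](C)(C)C(C)(C)C)/C(C)=C/CC/C(C)=C/CO[Si](C)(C)C(C)(C)C
F5 | step 3 | racemic (2E,6E)-8-hydroxy-3,7-dimethylundeca-2,6-dien-10-yn-1-yl acetate | C#CCC(O)/C(C)=C/CC/C(C)=C/COC(C)=O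
F6 | step 3 | (2E,6S,7S,8S)-6,7-epoxy-8-hydroxy-3,7-dimethylundec-2-en-10-yn-1-yl acetate | C#CC[C@H](O)[C@]1(C)O[C@H]1CC/C(C)=C/COC(C)=O
F7 | step 13 | (2R)-4-methyl-1-(triethylsilyloxy)pent-3-en-2-yl 4-nitrophenyl carbonate | CC(C)=C[C@H](CO[Si](CC)(CC)CC)OC(=O)Oc1ccc(cc1)[N+](=O)[O-]
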